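**Retrosynthetic overview**
- Ring A (C10, C5, C6, C7, C8, C9) carries the same 1-carbonylvinyl unit at C5 and at C7: C4(=C15H2)–C3 and C11(=C13H2)–C12. Both carbonyl carbons go back to CO. This leaves a 5,7-bis(enol triflate) in which the cis C8–OH closes lactone ring B and methanol caps C3.
- The bis(triflate) comes from the 5,7-diacetyl compound. The cis C7-acetyl/C8-oxygen pair arises from a 1,2-hydride shift in a C7–C8 epoxy carbinol, and the C5 acetyl from a C4 boronate.
- C6 is reduced while C7 is still sp2 (2-iodoenone). C5 is set by enolate protonation, C10 by vinylcopper addition anti to O9, and C9 by CBS reduction.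
- Ring A is bought as 2-methylcyclohex-2-enone and ring B closes in the key step. The two esters and the aldehyde are finished last, with C3 kept as a silyl ether while O6 is free.

Key step: step 17

Remark: atoms carry elemane numbers, "top" is the face of ring A that bears the C10 vinyl group. Centres at C4, C11 and C12 that are later oxidised away are carried as epimer mixtures and left undefined in the SMILES. Angelic acid and (R)-2-methylbutanoic acid are taken as purchasable single isomers.

Step 1
Reactants: 1 2-methylcyclohex-2-en-1-one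
Product: 2 (S)-2-methylcyclohex-2-en-1-ol
Conditions: (R)-Me-CBS [(R)-1-methyl-3,3-diphenyltetrahydro-1H,3H-pyrrolo[1,2-c][1,3,2]oxazaborole] (10 mol %), BH3·SMe2, THF, −20 °C; MeOH, then water
Reagents that add atoms: none
Why: Corey–Bakshi–Shibata reduction, in which the α-methylated alkenyl arm acts as the large and the CH2 arm as the small substituent, so the (R)-catalyst should give the S carbinol, the future C9.

Step 2
Reactants: 2 (S)-2-methylcyclohex-2-en-1-ol
Product: 3 (S)-tert-butyldimethylsilyl ether of 2
Conditions: tBuMe2SiCl, imidazole, DMF, rt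
Reagents that add atoms: tert-butyldimethylsilyl chloride CC(C)(C)[Si](C)(C)Cl
Why: Routine imidazole-promoted silylation that touches no stereocentre and installs the bulky ether which steers step 4.

Step 3
Reactants: 3 (S)-tert-butyldimethylsilyl ether of 2
Product: 4 (S)-4-(tert-butyldimethylsilyloxy)-3-methylcyclohex-2-en-1-one
Conditions: Rh2(cap)4 (dirhodium tetracaprolactamate, 1 mol %), tBuOOH (70 % in water, 5 equiv), 1,2-dichloroethane, 40 °C
Reagents that add atoms: tert-butyl hydroperoxide CC(C)(C)OO
Why: Dirhodium-catalysed allylic oxidation attacks the only ring CH2 next to the alkene (future C6) faster than the methyl group or the oxygen-bearing C9–H, which gives the enone with C9 intact.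

Step 4
Reactants: 4 (S)-4-(tert-butyldimethylsilyloxy)-3-methylcyclohex-2-en-1-one; 5 vinylmagnesium bromide; 6 acetaldehyde
Product: 8 4-(tert-butyldimethylsilyloxy)-2-(1-hydroxyethyl)-3-methyl-3-vinylcyclohexan-1-one (vinyl trans to the silyl ether; C5/C4 epimers), via bromomagnesium enolate 7 (not isolated)
Conditions: CuBr·SMe2 (20 mol %), THF/Me2S, −40 °C; then 6 (5 equiv), −78 °C; aq. NH4Cl
Reagents that add atoms: none
Why: Copper-catalysed 1,4-addition followed by aldol trapping, in which the C9 silyl ether, held pseudo-axial by allylic 1,2-strain with the C10 methyl group, closes the bottom face so that vinyl enters from the top and fixes C10, while the C5 and C4 centres do not matter because step 5 erases them.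

Step 5
Reactants: 8 aldol
Product: 10 (Z)-2-ethylidene-4-(tert-butyldimethylsilyloxy)-3-methyl-3-vinylcyclohexan-1-one, via mesylate 9 (not isolated)
Conditions: MeSO2Cl, Et3N, CH2Cl2, 0 °C; then DBU, rt
Reagents that add atoms: methanesulfonyl chloride CS(=O)(=O)Cl (atoms kept only in 9)
Why: Mesylation and E1cB elimination of a β-hydroxy ketone, which makes C5 planar again with the C15 methyl group turned away from the quaternary C10; either alkene isomer serves in step 6.

Step 6
Reactants: 10 ethylidene enone; 11 bis(pinacolato)diboron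
Product: 12 2-[1-(pinacolboryl)ethyl] ketone with H5 on the top face (side chain bottom and trans to vinyl; C4 epimers)
Conditions: CuCl (5 mol %), Xantphos (5 mol %), NaOtBu (10 mol %), MeOH (2 equiv), THF, 0 °C → rt
Reagents that add atoms: none
Why: Copper-catalysed conjugate borylation puts boron on C4, and methanol should protonate the C5=C6 enolate from the top, because the bottom face carries both the C10 methyl group and the C9 silyl ether; an electrophilic carbon would enter on that same top face and give the wrong C5 epimer, which is why hydrogen is delivered last.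

Step 7
Reactants: 12 boronate ketone
Product: 14 C7=C8 enone (C6 ketone), via trimethylsilyl enol ether 13 (not isolated)
Conditions: LiN(iPr)2, Me3SiCl, THF, −78 °C; crude 13, Pd(OAc)2 (1.1 equiv), MeCN, rt
Reagents that add atoms: chlorotrimethylsilane C[Si](C)(C)Cl (atoms kept only in 13)
Why: Saegusa–Ito oxidation, in which kinetic deprotonation takes the C7 methylene rather than the crowded C5 methine and quaternary C10 allows unsaturation only towards C8.

Step 8
Reactants: 14 enone
Product: 15 2-iodoenone (iodine on C7)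
Conditions: I2, pyridine/CH2Cl2 (1:1), rt
Reagents that add atoms: iodine [I][I]
Why: α-Iodination of a cyclic enone by the pyridine addition, iodination, elimination sequence, which gives C7 a handle while keeping it sp2 for the next step.

Step 9
Reactants: 15 2-iodoenone
Product: 16 allylic alcohol with O6 on the bottom face (cis to the C5 side chain)
Conditions: NaBH4, CeCl3·7H2O, MeOH, −78 → −20 °C
Reagents that add atoms: none
Why: Luche 1,2-reduction in which hydride should come from the top, since the bottom trajectory at C6 meets the syn-axial C10 methyl group and the C5 side chain and planar C7 leaves the top open, so C6 is set before C7 receives its axial substituent.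

Step 10
Reactants: 16 allylic alcohol
Product: 17 O6 triethylsilyl ether
Conditions: Et3SiOTf, 2,6-lutidine, CH2Cl2, −78 → 0 °C
Reagents that add atoms: triethylsilyl triflate CC[Si](CC)(CC)OS(=O)(=O)C(F)(F)F
Why: Silyl triflate silylation suited to a hindered secondary alcohol; no stereocentre changes.

Step 11
Reactants: 17 O6 triethylsilyl ether
Product: 18 C4 carbinol
Conditions: NaBO3·4H2O, THF/H2O (1:1), rt
Reagents that add atoms: sodium perborate [Na+].[Na+].O[B-]1(O)OO[B-](O)(O)OO1
Why: Perborate oxidation of a secondary alkylboronate (1,2-shift from boron to oxygen), mild enough to spare the alkenyl iodide and both silyl ethers.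

Step 12
Reactants: 18 C4 carbinol
Product: 19 5-acetyl 7-iodo compound (C4 methyl ketone)
Conditions: Dess–Martin periodinane, CH2Cl2, 0 °C → rt
Reagents that add atoms: none
Why: Dess–Martin oxidation removes the C4 centre, and C5, now α to a ketone, already has the stable arrangement (equatorial acetyl, with O6 held pseudo-axial by allylic strain with iodine).

Step 13
Reactants: 19 5-acetyl 7-iodo compound; 6 acetaldehyde
Product: 20 C7 (1-hydroxyethyl) allylic alcohol (C11 epimers)
Conditions: CrCl2 (6 equiv), NiCl2 (2 mol %), 6 (5 equiv), DMF, rt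
Reagents that add atoms: none
Why: Nozaki–Hiyama–Kishi coupling, in which nickel activates the C7–I bond and the alkenyl species of trivalent chromium adds to the aldehyde but not to the C4 ketone; both C11 epimers are used.

Step 14
Reactants: 20 allylic alcohol
Product: 21 C7–C8 epoxy carbinol with the epoxide oxygen on the top face
Conditions: VO(acac)2 (5 mol %), tBuOOH (decane, 1.5 equiv), CH2Cl2, 0 °C → rt
Reagents that add atoms: tert-butyl hydroperoxide CC(C)(C)OO
Why: Hydroxyl-directed vanadium-catalysed epoxidation selects the allylic C7=C8 bond over the remote vinyl group, and oxygen should arrive on the top face because the O6 and O9 silyl ethers close the bottom, which sets C8.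

Step 15
Reactants: 21 epoxy carbinol
Product: 23 5,7-diacetyl compound with O8 as trimethylsilyl ether (acetyl and O8 both top at C7/C8), via C11 trimethylsilyl ether 22 (not isolated)
Conditions: Me3SiOTf (1.3 equiv), 2,6-lutidine (1.5 equiv), CH2Cl2, −78 → −40 °C
Reagents that add atoms: trimethylsilyl triflate C[Si](C)(C)OS(=O)(=O)C(F)(F)F
Why: Semipinacol (non-aldol aldol) rearrangement of a 2,3-epoxy alcohol, in which the silylated epoxide ionises at tertiary C7 and the C11 hydride migrates anti to the leaving oxygen, that is from the bottom, so that C7 is inverted (H7 bottom, acetyl top, trans to O6) while C8 keeps its top oxygen, which emerges already silylated.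

Step 16
Reactants: 23 5,7-diacetyl compound
Product: 25 5,7-bis(enol triflate) with free C8 hydroxyl, via O8-trimethylsilyl bis(enol triflate) 24 (not isolated)
Conditions: KN(SiMe3)2 (2.5 equiv), THF, −78 °C, inverse addition; N-(5-chloro-2-pyridyl)bis(trifluoromethanesulfonimide) (2.6 equiv), −78 °C; crude 24, citric acid, MeOH, 0 °C
Reagents that add atoms: N-(5-chloro-2-pyridyl)bis(trifluoromethanesulfonimide) O=S(=O)(N(c1ccc(Cl)cn1)S(=O)(=O)C(F)(F)F)C(F)(F)F
Why: Kinetic enolisation and O-triflation, in which the bulky amide removes methyl protons (C15, C13) rather than the crowded C5 and C7 methines, so both alkenes end terminal, no β-silyloxy group is expelled and the trans 1,3-arms cannot undergo aldol closure; mild methanolysis then removes only the trimethylsilyl group, so O8–H never sits next to the C11 ketone.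

Step 17
Reactants: 25 5,7-bis(enol triflate) with free C8 hydroxyl; 26 carbon monoxide; 27 methanol
Product: 28 α-methylene lactone bearing the C5 methyl acrylate
Conditions: Pd(PPh3)4 (10 mol %), CO (1 atm), Et3N (4 equiv), MeOH/DMF (1:1), 50 °C
Reagents that add atoms: none
Why: Zerovalent palladium adds oxidatively to both alkenyl C–OTf bonds, CO inserts into each alkenyl–palladium bond (forming C4–C3 and C11–C12), and the two acylpalladium species are cleaved by oxygen nucleophiles while Et3N takes up triflic acid. The closest known reactions are the methoxycarbonylation of enol triflates to 2-substituted acrylates and the carbonylative cyclisation of hydroxy alkenyl triflates to α-methylene-γ-butyrolactones, which use the same catalyst, base and CO pressure. Ring B closes by 5-exo-trig attack of O8 on acyl carbon C12, possible because the axial C7 arm and the equatorial C8 oxygen are cis; if methanol reaches C12 first, the cis γ-hydroxy ester should lactonise in the same basic medium, so both paths lead to 28. No stereocentre is created, and C5, C7 and C8 are not at risk because the former ketone α-carbons are now only allylic. Selective capture (O8 at C12, methanol at C3) is secured by silylation of O6 and O9. Methanolysis at C3 must outrun 5-exo acylpalladation of the C10 vinyl group, which methanol as co-solvent in large excess secures, and carbopalladation before CO insertion could only form a cyclobutane or proceed 5-endo.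

Step 18
Reactants: 28 α-methylene lactone bearing the C5 methyl acrylate
Product: 29 α-methylene lactol with C3 allylic alcohol (C12 epimers)
Conditions: iBu2AlH (3.3 equiv), CH2Cl2, −78 °C; aq. potassium sodium tartrate
Reagents that add atoms: none
Why: Low-temperature iBu2AlH reduction, in which the lactone stops at the aluminium hemiacetal while the acrylate takes two hydrides in 1,2-fashion, so C12 (lactol) and C3 (primary alcohol) become distinguishable.

Step 19
Reactants: 29 lactol alcohol
Product: 30 C3 tert-butyldiphenylsilyl ether of the lactol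
Conditions: tBuPh2SiCl (1.1 equiv), imidazole, CH2Cl2, 0 °C
Reagents that add atoms: tert-butyldiphenylsilyl chloride CC(C)(C)[Si](Cl)(c1ccccc1)c1ccccc1
Why: The bulky silyl chloride should take the primary allylic alcohol ahead of the hemiacetal hydroxyl, which keeps C3 at the alcohol level so that a free O6–H cannot later form a five-membered lactol with a C3 aldehyde.

Step 20
Reactants: 30 silylated lactol
Product: 31 α-methylene lactone with C3 silyl ether
Conditions: MnO2 (activated, excess), CH2Cl2, rt
Reagents that add atoms: none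
Why: MnO2 oxidation of an allylic hemiacetal restores the α-methylene-γ-butyrolactone without touching silyl ethers or alkenes.

Step 21
Reactants: 31 α-methylene lactone with C3 silyl ether
Product: 32 C6 alcohol
Conditions: HF·pyridine, pyridine, THF, 0 °C → rt
Reagents that add atoms: none
Why: Buffered fluoride cleaves the triethylsilyl ether well before the tert-butyldimethylsilyl and tert-butyldiphenylsilyl ethers, in line with the usual order of silyl ether lability.

Step 22
Reactants: 32 C6 alcohol; 33 angelic acid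
Product: 35 O6 angelate, via angelic 2,4,6-trichlorobenzoic anhydride 34 (not isolated)
Conditions: 33, 2,4,6-Cl3C6H2COCl, Et3N, toluene, rt; then 32, 80 °C, no DMAP
Reagents that add atoms: 2,4,6-trichlorobenzoyl chloride O=C(Cl)c1c(Cl)cc(Cl)cc1Cl (atoms kept only in 34)
Why: Yamaguchi-type mixed-anhydride esterification without a nucleophilic catalyst, the usual way to acylate a hindered alcohol with angelic acid while keeping the Z alkene.

Step 23
Reactants: 35 O6 angelate
Product: 36 C3,C9 diol
Conditions: HF·pyridine (excess), THF, rt → 40 °C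
Reagents that add atoms: none
Why: Acidic fluoride removes both remaining silyl ethers in one operation and leaves the angelate, the lactone and the alkenes unchanged.

Step 24
Reactants: 36 C3,C9 diol
Product: 37 C3 enal with free C9 hydroxyl
Conditions: MnO2 (activated, excess), CH2Cl2, rt
Reagents that add atoms: none
Why: MnO2 oxidises only the primary allylic alcohol and leaves the saturated secondary C9 hydroxyl untouched.

Step 25
Reactants: 37 C3 enal with free C9 hydroxyl; 38 (R)-2-methylbutanoic acid
Product: 39 target CNP0295282.1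
Conditions: dicyclohexylcarbodiimide, DMAP (10 mol %), CH2Cl2, 0 °C → rt
Reagents that add atoms: none
Why: Steglich esterification of the equatorial C9 alcohol; the acyl stereocentre comes with the acid and should survive at low DMAP loading and low temperature, and O8 is tied up in the lactone so no acyl migration is possible.

**Compound list**
1 | 2-methylcyclohex-2-en-1-one | CC1=CCCCC1=O | starting material
2 | (S)-2-methylcyclohex-2-en-1-ol | CC1=CCCC[C@@H]1O | intermediate
3 | (S)-tert-butyldimethylsilyl ether of 2 | CC1=CCCC[C@@H]1O[Si](C)(C)C(C)(C)C | intermediate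
4 | (S)-4-(tert-butyldimethylsilyloxy)-3-methylcyclohex-2-en-1-one | CC1=CC(=O)CC[C@@H]1O[Si](C)(C)C(C)(C)C | intermediate
5 | vinylmagnesium bromide | C=C[Mg]Br | starting material
6 | acetaldehyde | CC=O | starting material
7 | bromomagnesium C5=C6 enolate after vinyl addition | C=C[C@@]1(C)C=C(O[Mg]Br)CC[C@@H]1O[Si](C)(C)C(C)(C)C | intermediate
8 | aldol, 2-(1-hydroxyethyl)-3-methyl-3-vinyl ketone (C5/C4 epimers) | C=C[C@@]1(C)C(C(C)O)C(=O)CC[C@@H]1O[Si](C)(C)C(C)(C)C | intermediate
9 | mesylate of 8 | C=C[C@@]1(C)C(C(C)OS(C)(=O)=O)C(=O)CC[C@@H]1O[Si](C)(C)C(C)(C)C | intermediate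
10 | (Z)-2-ethylidene enone | C=C[C@@]1(C)/C(=C/C)C(=O)CC[C@@H]1O[Si](C)(C)C(C)(C)C | intermediate
11 | bis(pinacolato)diboron | CC1(C)OB(OC1(C)C)B1OC(C)(C)C(C)(C)O1 | starting material
12 | C4 pinacol boronate ketone, side chain trans to vinyl | C=C[C@@]1(C)[C@H](C(C)B3OC(C)(C)C(C)(C)O3)C(=O)CC[C@@H]1O[Si](C)(C)C(C)(C)C | intermediate
13 | C6=C7 trimethylsilyl enol ether of 12 | C=C[C@@]1(C)[C@H](C(C)B3OC(C)(C)C(C)(C)O3)C(O[Si](C)(C)C)=CC[C@@H]1O[Si](C)(C)C(C)(C)C | intermediate
14 | C7=C8 enone | C=C[C@@]1(C)[C@H](C(C)B3OC(C)(C)C(C)(C)O3)C(=O)C=C[C@@H]1O[Si](C)(C)C(C)(C)C | intermediate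
15 | 7-iodoenone | C=C[C@@]1(C)[C@H](C(C)B3OC(C)(C)C(C)(C)O3)C(=O)C(I)=C[C@@H]1O[Si](C)(C)C(C)(C)C | intermediate
16 | C6 allylic alcohol, O6 cis to the C5 chain | C=C[C@@]1(C)[C@H](C(C)B3OC(C)(C)C(C)(C)O3)[C@H](O)C(I)=C[C@@H]1O[Si](C)(C)C(C)(C)C | intermediate
17 | O6 triethylsilyl ether | C=C[C@@]1(C)[C@H](C(C)B3OC(C)(C)C(C)(C)O3)[C@H](O[Si](CC)(CC)CC)C(I)=C[C@@H]1O[Si](C)(C)C(C)(C)C | intermediate
18 | C4 carbinol | C=C[C@@]1(C)[C@H](C(C)O)[C@H](O[Si](CC)(CC)CC)C(I)=C[C@@H]1O[Si](C)(C)C(C)(C)C | intermediate
19 | 5-acetyl 7-iodo compound | C=C[C@@]1(C)[C@H](C(C)=O)[C@H](O[Si](CC)(CC)CC)C(I)=C[C@@H]1O[Si](C)(C)C(C)(C)C | intermediate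
20 | C7 (1-hydroxyethyl) allylic alcohol | C=C[C@@]1(C)[C@H](C(C)=O)[C@H](O[Si](CC)(CC)CC)C(C(C)O)=C[C@@H]1O[Si](C)(C)C(C)(C)C | intermediate
21 | C7–C8 epoxy carbinol, epoxide on the top face | C=C[C@@]1(C)[C@H](C(C)=O)[C@H](O[Si](CC)(CC)CC)[C@@]2(C(C)O)O[C@H]2[C@@H]1O[Si](C)(C)C(C)(C)C | intermediate
22 | C11 trimethylsilyl ether of 21 | C=C[C@@]1(C)[C@H](C(C)=O)[C@H](O[Si](CC)(CC)CC)[C@@]2(C(C)O[Si](C)(C)C)O[C@H]2[C@@H]1O[Si](C)(C)C(C)(C)C | intermediate
23 | 5,7-diacetyl compound, O8 trimethylsilyl ether | C=C[C@@]1(C)[C@H](C(C)=O)[C@H](O[Si](CC)(CC)CC)[C@@H](C(C)=O)[C@@H](O[Si](C)(C)C)[C@@H]1O[Si](C)(C)C(C)(C)C | intermediate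
24 | O8-trimethylsilyl 5,7-bis(enol triflate) | C=C[C@@]1(C)[C@H](C(=C)OS(=O)(=O)C(F)(F)F)[C@H](O[Si](CC)(CC)CC)[C@@H](C(=C)OS(=O)(=O)C(F)(F)F)[C@@H](O[Si](C)(C)C)[C@@H]1O[Si](C)(C)C(C)(C)C | intermediate
25 | 5,7-bis(enol triflate) with free C8 hydroxyl | C=C[C@@]1(C)[C@H](C(=C)OS(=O)(=O)C(F)(F)F)[C@H](O[Si](CC)(CC)CC)[C@@H](C(=C)OS(=O)(=O)C(F)(F)F)[C@@H](O)[C@@H]1O[Si](C)(C)C(C)(C)C | intermediate
26 | carbon monoxide | [C-]#[O+] | starting material
27 | methanol | CO | starting material
28 | α-methylene lactone bearing the C5 methyl acrylate | C=C[C@@]1(C)[C@H](C(=C)C(=O)OC)[C@H](O[Si](CC)(CC)CC)[C@H]2C(=C)C(=O)O[C@H]2[C@@H]1O[Si](C)(C)C(C)(C)C | intermediate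
29 | α-methylene lactol with C3 allylic alcohol | C=C[C@@]1(C)[C@H](C(=C)CO)[C@H](O[Si](CC)(CC)CC)[C@H]2C(=C)C(O)O[C@H]2[C@@H]1O[Si](C)(C)C(C)(C)C | intermediate
30 | C3 tert-butyldiphenylsilyl ether of the lactol | C=C[C@@]1(C)[C@H](C(=C)CO[Si](c3ccccc3)(c3ccccc3)C(C)(C)C)[C@H](O[Si](CC)(CC)CC)[C@H]2C(=C)C(O)O[C@H]2[C@@H]1O[Si](C)(C)C(C)(C)C | intermediate
31 | α-methylene lactone with C3 silyl ether | C=C[C@@]1(C)[C@H](C(=C)CO[Si](c3ccccc3)(c3ccccc3)C(C)(C)C)[C@H](O[Si](CC)(CC)CC)[C@H]2C(=C)C(=O)O[C@H]2[C@@H]1O[Si](C)(C)C(C)(C)C | intermediate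
32 | C6 alcohol | C=C[C@@]1(C)[C@H](C(=C)CO[Si](c3ccccc3)(c3ccccc3)C(C)(C)C)[C@H](O)[C@H]2C(=C)C(=O)O[C@H]2[C@@H]1O[Si](C)(C)C(C)(C)C | intermediate
33 | angelic acid, (Z)-2-methylbut-2-enoic acid | C/C=C(/C)C(=O)O | starting material
34 | angelic 2,4,6-trichlorobenzoic anhydride | C/C=C(/C)C(=O)OC(=O)c1c(Cl)cc(Cl)cc1Cl | intermediate
35 | O6 angelate | C=C[C@@]1(C)[C@H](C(=C)CO[Si](c3ccccc3)(c3ccccc3)C(C)(C)C)[C@H](OC(=O)/C(C)=C\C)[C@H]2C(=C)C(=O)O[C@H]2[C@@H]1O[Si](C)(C)C(C)(C)C | intermediate
36 | C3,C9 diol | C=C[C@@]1(C)[C@H](C(=C)CO)[C@H](OC(=O)/C(C)=C\C)[C@H]2C(=C)C(=O)O[C@H]2[C@@H]1O | intermediate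
37 | C3 enal with free C9 hydroxyl | C=C[C@@]1(C)[C@H](C(=C)C=O)[C@H](OC(=O)/C(C)=C\C)[C@H]2C(=C)C(=O)O[C@H]2[C@@H]1O | intermediate
38 | (R)-2-methylbutanoic acid | CC[C@@H](C)C(=O)O | starting material
39 | CNP0295282.1 | C=C[C@@]1(C)[C@H](C(=C)C=O)[C@H](OC(=O)/C(C)=C\C)[C@H]2C(=C)C(=O)O[C@H]2[C@@H]1OC(=O)[C@H](C)CC | target

Total step count: 25. Longest linear sequence: 25 steps (1 → 39; all other partners are bought).

**Three steps most likely to fail**

**Step 17 (twin carbonylation).**
- The two alkenyl triflates may carbonylate at different rates.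
- The free hydroxyl may slow the catalyst.
- The C3 acylpalladium may add to the C10 vinyl group before methanol captures it.
- Fallback: it sets out from 24, isolated instead of being desilylated in step 16.
  - Two-fold methoxycarbonylation with O8 still silylated (Pd(OAc)2, PPh3, Et3N, CO, methanol as solvent) should give the O8-silylated bis(methyl acrylate) F1.
  - Citric acid in methanol frees the hydroxy diester F2.
  - Camphorsulfonic acid in toluene closes ring B by transesterification, which returns to the route at 28.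
  - Lactone closure is thus separated from the palladium chemistry.

**Step 15 (hydride shift).**
- Methyl migration may compete with hydride migration.
- Neighbouring oxygens may take part at the C7 cation.
- The ketones may undergo enol silylation.
- Fallback: it sets out from 19 and uses a primary carbinol, where only hydride can migrate.
  - Stille coupling with (tributylstannyl)methanol (Pd(PPh3)4, toluene) gives the C7 hydroxymethyl alkene F3.
  - VO(acac)2/tBuOOH gives the top-face epoxy alcohol F4.
  - Me3SiOTf/2,6-lutidine gives the C7 aldehyde with O8 trimethylsilyl ether F5.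
  - MeTi(OiPr)3 adds to the aldehyde but not to the C4 ketone and gives the C11 carbinol F6.
  - Dess–Martin oxidation returns to the route at 23.

**Step 22 (angeloylation).**
- Acyl transfer to the axial, doubly flanked O6–H may be slow.
- Long heating may cause Z to E isomerisation of the angelate.
- Fallback: it sets out from 32.
  - Steglich esterification with 2-[bis(2,2,2-trifluoroethoxy)phosphoryl]propanoic acid gives the phosphonopropionate F7.
  - Still–Gennari olefination (KN(SiMe3)2, 18-crown-6, THF, −78 °C, then 6) builds the Z alkene on the ester already in place and returns to the route at 35.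

Further compounds
F1 | step 17 | O8-trimethylsilyl 5,7-bis(methyl acrylate) | C=C[C@@]1(C)[C@H](C(=C)C(=O)OC)[C@H](O[Si](CC)(CC)CC)[C@@H](C(=C)C(=O)OC)[C@@H](O[Si](C)(C)C)[C@@H]1O[Si](C)(C)C(C)(C)C
F2 | step 17 | C8 hydroxy 5,7-bis(methyl acrylate) | C=C[C@@]1(C)[C@H](C(=C)C(=O)OC)[C@H](O[Si](CC)(CC)CC)[C@@H](C(=C)C(=O)OC)[C@@H](O)[C@@H]1O[Si](C)(C)C(C)(C)C
F3 | step 15 | C7 hydroxymethyl alkene | C=C[C@@]1(C)[C@H](C(C)=O)[C@H](O[Si](CC)(CC)CC)C(CO)=C[C@@H]1O[Si](C)(C)C(C)(C)C
F4 | step 15 | top-face C7–C8 epoxide with primary carbinol | C=C[C@@]1(C)[C@H](C(C)=O)[C@H](O[Si](CC)(CC)CC)[C@@]2(CO)O[C@H]2[C@@H]1O[Si](C)(C)C(C)(C)C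
F5 | step 15 | C7 aldehyde with O8 trimethylsilyl ether | C=C[C@@]1(C)[C@H](C(C)=O)[C@H](O[Si](CC)(CC)CC)[C@@H](C=O)[C@@H](O[Si](C)(C)C)[C@@H]1O[Si](C)(C)C(C)(C)C
F6 | step 15 | C11 carbinol with O8 trimethylsilyl ether | C=C[C@@]1(C)[C@H](C(C)=O)[C@H](O[Si](CC)(CC)CC)[C@@H](C(C)O)[C@@H](O[Si](C)(C)C)[C@@H]1O[Si](C)(C)C(C)(C)C
F7 | step 22 | O6 2-[bis(2,2,2-trifluoroethoxy)phosphoryl]propanoate | C=C[C@@]1(C)[C@H](C(=C)CO[Si](c3ccccc3)(c3ccccc3)C(C)(C)C)[C@H](OC(=O)C(C)P(=O)(OCC(F)(F)F)OCC(F)(F)F)[C@H]2C(=C)C(=O)O[C@H]2[C@@H]1O[Si](C)(C)C(C)(C)C
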